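**Remark (numbering and one assumption).** Eremophilane numbering is used throughout: ring A = C1–C5 and C10, ring B = C5–C10, C14 = methyl on C5, C15 = methyl on C4, C11–C13 = the three-carbon unit on C7, and β = the face that carries C14. In carane terms C1/C2/C3/C4/C5/C6/C7 correspond to C7/C6/C5/C10/C9/C8/C11. (E)-3-Methylpent-2-enoic acid is assumed to be bought as the pure E isomer.

## Structural features

The target is an eremophilane: a trans-fused decalin in which ring A carries the axial 2α-hydroxyl and the equatorial methyl C15 on C4, and ring B carries the isopropenyl group on C7, a free hydroxyl on C8 and the (E)-3-methylpent-2-enoate on O9; the rings share the quaternary C5 (angular methyl C14) and C10 (H). There are seven stereocentres (C2, C4, C5, C7, C8, C9, C10), six of them contiguous along C4–C5–C10–C9–C8–C7. C14, C15 and the isopropenyl group lie on the β face and H10, O2, O8 and O9 on the α face, so in the chair–chair form the isopropenyl group is axial and 1,3-syn to C14, O8 is axial and anti to it, and O9 is equatorial and cis to O8. The axial C7 substituent is the thermodynamically disfavoured epimer: C7 cannot be set or repaired by equilibration, must never sit next to a carbonyl group once the side chain is free, and a free cation at C11 would invite hydride shift or proton loss from C7. Fragile groups are the isopropenyl alkene (acid, electrophilic oxidants, hydroboration, hydrogenation), the β,β-disubstituted enoate (E geometry, deconjugation) and the cis-diol monoester (O9 to O8 acyl migration under base). The real difficulty is the contrathermodynamic C7 centre beside the cis-8,9-diol, together with the quaternary C5 flanked by the cis C4 methyl and the trans ring fusion. The feature exploited is that C11 carries two one-carbon groups and is bonded to C7: one extra bond from C11 to C8 turns ring B plus C11–C14 into the carane skeleton of (+)-3-carene, whose C1 already has the configuration needed at C7. In one sentence: late cleavage of the C8–C11 cyclopropane bond of a tricyclic cyclopropyl ketone, in which ring B and the side chain are still the intact carane nucleus, releases the axial C7 side chain and a C8=C9 enol ether.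

## Logic of the disconnections

**23 ⇒ 22.** The O2–Si bond is cut. C2–OH must be masked while C9 is a ketone and while the 8,9-diol is differentiated. The gain is small; the demand is a desilylation that neither moves the acyl group from O9 to O8 nor touches the isopropenyl group, hence acidic fluoride.

**22 ⇒ 20 + 21.** The O9–acyl bond is cut. This removes six carbons and the E-alkene in one convergent step. The forward esterification must choose the equatorial O9 over the axial O8 and must not isomerise the acyl donor.

**20 ⇒ 19.** The C9–H bond is cut (carbinol back to ketone). A C9 carbonyl is what gives access to C8 and, earlier, activates the cyclopropane. The forward reduction must place O9 equatorial (α), which calls for a thermodynamically and chelation-controlled electron-transfer reduction instead of a hydride.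

**19 ⇒ 16.** The C8–O bond and the C11=C12 π bond are removed together. Both arise from one latent array, a C8=C9 silyl enol ether and a tertiary selenide on C11. This replaces the labile alkene and the α-ketol by robust precursors. The oxidant must attack the enol ether from the α face and the selenoxide must eliminate into a methyl group, not into C7.

**16 ⇒ 15 (key).** The C8–C11 bond is re-formed, which closes the gem-dimethylcyclopropane. In 15 the C7 centre is locked in a cis-fused three-membered ring, the isopropenyl alkene does not yet exist during hydroboration and hydride steps, and ring B with C11–C14 maps onto 1. The forward cleavage must be specific for C8–C11, must deliver the enol ether toward C8, and must be nucleophile-assisted so that no free cation appears at C11.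

**15 ⇒ 13 (through 14).** The O2–Si and C2–H bonds are cut. The gain is a symmetrical oxidation level (dione). The forward step must reduce the C2 ketone only, and from the equatorial direction.

**13 ⇒ 10 (through 12).** The C9–O and C10–H bonds are removed as the elements of water across C9=C10. Hydroboration is the one operation that oxygenates C9 and sets H10 trans to C14 at once. It must add from the α face.

**10 ⇒ 8.** The alkene is moved from C9=C10 into conjugation (C1=C10). 8 is a Robinson annulation product. The forward step needs kinetic α-protonation of the extended dienolate.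

**8 ⇒ 4 + 5.** The C4–C5 and C1=C10 bonds are cut. One annulation brings in all ring A carbons with C15 and the C2 oxygen. The Michael addition must occur at the methine carbon C5, on the face opposite the cyclopropane, with C15 cis to C14.

**4 ⇒ 1 (through 3).** The C10=O is traced back to the C5=C10 alkene. The forward steps are anti-Markovnikov hydration and oxidation, which place oxygen regiospecifically at C10.

## Other disconnections considered

**Alternative 1:** (the first that comes to mind) Cut C5–C6 and C9=C10. Forward, a Robinson annulation of the ring A ketone A1 with methyl vinyl ketone would give octalone A2. Ring B would then be dressed by reductive enolate trapping and α-hydroxylation for O9, formation of a Δ7 alkene, hydroxyl-directed epoxidation to A3, and trans-diaxial (Fürst–Plattner) opening at C7 with an isopropenyl cuprate. The chosen plan is preferred on three grounds: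
- the annulation delivers only a bare ring B, so C7, C8, C9, C10 and all three ring B substituents would follow one operation at a time (about eight steps);
- the carbon nucleophile would have to enter C7 intermolecularly along the axial trajectory that is 1,3-syn to C14;
- A1, with three stereocentres, needs its own asymmetric synthesis, whereas the chosen plan takes ring B, C11–C14 and the absolute configuration of C7 from 1 and unveils the side chain intramolecularly.

**Alternative 2:** Cut C1–C10 and C4–C5. Forward, a Diels–Alder union of 2-methylcyclohex-2-en-1-one with silyloxydiene A4 (made from 5) would give A5 and set C4, C5 and C10 in one step. The chosen plan is preferred because: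
- suprafacial addition gives the cis ring fusion (H10 cis to C14), and with the carbonyl at C6 the C10 centre is not enolisable and cannot be turned trans;
- the endo transition state places C15 trans to C14;
- the C6 carbonyl would have to be deleted and C7–C9 would remain bare;
- absolute control would need a chiral Lewis acid acting on a poorly reactive α-substituted enone.

**Alternative 3:** Cut C7–C8. Forward, an intramolecular carbonyl-ene reaction of aldehyde A6 (prenyl group on C5, oxygenated two-carbon aldehyde on C10) would close ring B and create O8–H and the isopropenyl group at once, giving A7. The chosen plan is preferred because: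
- a concerted ene reaction needs the carbonyl oxygen within reach of the allylic hydrogen, so O8 and C11 must be gauche about the new C7–C8 bond;
- in a ring B locked by the trans-fused ring A this leads to the diequatorial 7α-isopropenyl/8β-hydroxy isomer A7 (or to cis isomers), not to the anti, diaxial 7β/8α arrangement of the target;
- A6 also needs acyclic stereocontrol at C9 and C10 next to a quaternary C5.

Key step: step 9

## Steps

Step 1
Reactants: 1 (+)-3-carene [(1S,6R)-3,7,7-trimethylbicyclo[4.1.0]hept-3-ene]
Product: 3 (1S,3R,4R,6R)-3,7,7-trimethylbicyclo[4.1.0]heptan-4-ol ((−)-4-isocaranol), via alkylborane 2 (not isolated)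
Conditions: BH3·THF, THF, 0 °C to 25 °C; then NaOH, H2O2, H2O, 0 °C
Reagents that add atoms: borane (as BH3·THF), B; hydrogen peroxide, OO
Why: Hydroboration–oxidation; borane adds syn to the C5=C10 alkene from the face opposite the gem-dimethylcyclopropane with boron on the less substituted C10, which places oxygen regiospecifically at the future C10 (the C5 and C10 centres formed here are erased in steps 2 and 3).

Step 2
Reactants: 3 (−)-4-isocaranol
Product: 4 (1S,3R,6R)-3,7,7-trimethylbicyclo[4.1.0]heptan-4-one ((−)-4-isocaranone)
Conditions: Dess–Martin periodinane, NaHCO3, CH2Cl2, 25 °C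
Reagents that add atoms: none
Why: Dess–Martin oxidation of a secondary alcohol under buffered, neutral conditions that leave the cyclopropane untouched; the now epimerisable C5 methine is converted into an enolate in step 3, so its configuration does not matter.

Step 3
Reactants: 4 (−)-4-isocaranone; 5 (E)-pent-3-en-2-one
Product: 8 (4S,5R,7S,8R)-8,11-cycloeremophil-1(10)-en-2-one, via diketone 6 (not isolated), via ketol 7 (not isolated)
Conditions: KOH (cat.), EtOH, 0 °C to 25 °C; then KOH, EtOH, reflux
Reagents that add atoms: none
Why: Robinson annulation (Michael addition, aldol condensation); under equilibrating base the more substituted enolate of 4 should be alkylated at the methine carbon C5 on the face opposite the gem-dimethylcyclopropane, as all reagents add to the corresponding alkene of 1, so C14 ends β and cis to the three-membered ring. The (E)-enone is expected to react through the compact cation-bridged transition state that is known to give the cis-vicinal dimethyl pattern (C15 cis to C14) with 2-methylcyclohexanones; aldol closure of the methyl ketone onto the C10 carbonyl and dehydration give the conjugated enone.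

Step 4
Reactants: 8 (4S,5R,7S,8R)-8,11-cycloeremophil-1(10)-en-2-one
Product: 10 (4S,5R,7S,8R)-8,11-cycloeremophil-9-en-2-one, via dienolate 9 (not isolated)
Conditions: t-BuOK, t-BuOH, 25 °C; then 10% aq. AcOH, 0 °C
Reagents that add atoms: none
Why: Kinetic deconjugation of an enone; excess t-BuOK forms the extended dienolate by removing a γ-proton at C9, and irreversible protonation is fastest at the α-carbon C1, which moves the alkene to C9=C10 where hydroboration can address C9 and C10; no stereocentre is formed.

Step 5
Reactants: 10 (4S,5R,7S,8R)-8,11-cycloeremophil-9-en-2-one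
Product: 12 (10αH)-8,11-cycloeremophilane-2ξ,9α-diol (both C2 epimers), via bis-boron adduct 11 (not isolated)
Conditions: BH3·THF (excess), THF, 0 °C to 25 °C; then NaOH, H2O2, H2O, 0 °C
Reagents that add atoms: borane (as BH3·THF), B; hydrogen peroxide, OO
Why: Hydroboration–oxidation; borane first reduces the C2 ketone (its configuration is irrelevant, it is re-oxidised in step 6) and then adds to the trisubstituted C9=C10 alkene with boron at C9 and hydrogen at C10, both from the α face, because the β face is screened by C14 on the adjacent C5 and by the cyclopropane with its endo methyl. Oxidation with retention gives the 9α-ol and, more importantly, the 10α-H trans ring fusion.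

Step 6
Reactants: 12 (10αH)-8,11-cycloeremophilane-2ξ,9α-diol
Product: 13 (10αH)-8,11-cycloeremophilane-2,9-dione
Conditions: Dess–Martin periodinane, NaHCO3, CH2Cl2, 0 °C to 25 °C
Reagents that add atoms: none
Why: Dess–Martin oxidation of both secondary alcohols under buffered conditions that do not enolise toward C10, so the trans fusion from step 5 is kept; the C9 ketone is the handle that later activates the cyclopropane.

Step 7
Reactants: 13 (10αH)-8,11-cycloeremophilane-2,9-dione
Product: 14 2α-hydroxy-(10αH)-8,11-cycloeremophilan-9-one
Conditions: LiBH(s-Bu)3 (L-Selectride, 1.05 equiv), THF, −78 °C; then H2O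
Reagents that add atoms: none
Why: Chemo- and stereoselective reduction with a bulky trialkylborohydride; the unhindered C2 ketone should react far faster than the C9 ketone, which is flanked by the ring fusion and the cyclopropane and deactivated by cyclopropyl conjugation. In the locked trans-decalin the hydride approaches C2 along the equatorial trajectory and gives the axial 2α-alcohol, as with 3-keto-5α-steroids.

Step 8
Reactants: 14 2α-hydroxy-(10αH)-8,11-cycloeremophilan-9-one
Product: 15 2α-(tert-butyldimethylsilyloxy)-(10αH)-8,11-cycloeremophilan-9-one
Conditions: TBSCl, imidazole, DMF, 40 °C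
Reagents that add atoms: tert-butyldimethylsilyl chloride, CC(C)(C)[Si](C)(C)Cl
Why: Silylation of the axial secondary alcohol; the TBS ether should survive the Lewis acid, peracid, dissolving-metal and carbodiimide steps and leaves with fluoride at the end.

Step 9
Reactants: 15 2α-(tert-butyldimethylsilyloxy)-(10αH)-8,11-cycloeremophilan-9-one
Product: 16 2α-(tert-butyldimethylsilyloxy)-11-(phenylselanyl)-9-(trimethylsilyloxy)eremophil-8-ene
Conditions: PhSeSiMe3 (1.5 equiv), ZnI2 (0.2 equiv), CH2Cl2, −20 °C to 0 °C; then Et3N, filtration through basic Al2O3
Reagents that add atoms: (phenylseleno)trimethylsilane, C[Si](C)(C)[Se]c1ccccc1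
Why: Homoconjugate (1,5-) ring opening of a cyclopropyl ketone by a silyl selenide, the selenium counterpart of the trimethylsilyl iodide opening of cyclopropyl ketones, which is the closest known reaction type. ZnI2 and the silyl group activate the C9 carbonyl; of the two cyclopropane bonds at C8 only the exocyclic C8–C11 bond lies nearly parallel to the carbonyl π* orbital (the C7–C8 ring-fusion bond lies near its nodal plane), and its cleavage puts the developing positive charge on the tertiary C11, so the stereoelectronic and the electronic factor select the same bond. The soft selenium nucleophile attacks C11 as the bond breaks, which should outrun the 1,2-hydride shift or proton loss from C7 that a free C11 cation would suffer. No ring is closed: the three-membered ring is opened and ring B is released as a cyclohexene whose enol ether double bond is fixed at C8=C9. No stereocentre is created: C7 keeps the configuration of C1 of 1 because neither the C7–C11 nor the C7–C6 bond is touched, C8 becomes trigonal and C11 achiral. The step needs bond selectivity (secured by orbital overlap and tertiary stabilisation), capture before rearrangement (secured by excess soft nucleophile, absence of base and low temperature) and integrity of C10 (secured because silylation of oxygen is coupled to C–C cleavage and not to enolisation toward C10).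

Step 10
Reactants: 16 2α-(tert-butyldimethylsilyloxy)-11-(phenylselanyl)-9-(trimethylsilyloxy)eremophil-8-ene
Product: 19 2α-(tert-butyldimethylsilyloxy)-8α-hydroxyeremophil-11-en-9-one, via selenoxide 17 (not isolated), via silyl ether 18 (not isolated)
Conditions: mCPBA (2.05 equiv), NaHCO3, CH2Cl2, −78 °C; Me2S; then diisopropylamine, −78 °C to 25 °C; then aq. citric acid, THF, 25 °C
Reagents that add atoms: 3-chloroperoxybenzoic acid, OOC(=O)c1cccc(Cl)c1
Why: One-pot Rubottom oxidation and selenoxide syn-elimination; the peracid should epoxidise the electron-rich C8=C9 silyl enol ether from the α face, anti to the bulky β side chain on the adjacent C7 and to C14, and silyl migration gives the 8α-silyloxy ketone. The selenide is oxidised at the same time and the selenoxide eliminates on warming into a methyl group (the C7 methine cannot reach the syn-periplanar geometry without severe eclipsing), which gives the isopropenyl group and leaves C7 untouched; mild acid removes the trimethylsilyl group.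

Step 11
Reactants: 19 2α-(tert-butyldimethylsilyloxy)-8α-hydroxyeremophil-11-en-9-one
Product: 20 2α-(tert-butyldimethylsilyloxy)eremophil-11-ene-8α,9α-diol
Conditions: Li, NH3(l), THF, t-BuOH, −78 °C; then NH4Cl
Reagents that add atoms: none
Why: Dissolving-metal reduction of a ketone; the lithium-bridged ketyl and carbanion should be protonated to the equatorial 9α-alkoxide, cis to O8, because the 9β epimer would be syn-axial to both C14 and the isopropenyl group and cannot share a lithium ion with the axial 8α-alkoxide. The alkoxide at C8 is too poor a leaving group for reductive cleavage and the isolated alkene is not reduced.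

Step 12
Reactants: 20 2α-(tert-butyldimethylsilyloxy)eremophil-11-ene-8α,9α-diol; 21 (E)-3-methylpent-2-enoic acid
Product: 22 2α-(tert-butyldimethylsilyloxy)-8α-hydroxyeremophil-11-en-9α-yl (E)-3-methylpent-2-enoate
Conditions: EDC·HCl, DMAP (0.2 equiv), CH2Cl2, 0 °C to 25 °C
Reagents that add atoms: none
Why: Steglich esterification; the equatorial 9α-hydroxyl should be acylated in preference to the axial 8α-hydroxyl, and any acyl migration would also favour the equatorial ester. The mild carbodiimide conditions avoid the ketene pathway that scrambles the geometry or position of the double bond of the acyl donor.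

Step 13
Reactants: 22 2α-(tert-butyldimethylsilyloxy)-8α-hydroxyeremophil-11-en-9α-yl (E)-3-methylpent-2-enoate
Product: 23 (2S,4S,5R,7R,8R,9S,10R)-2,8-dihydroxyeremophil-11-en-9-yl (E)-3-methylpent-2-enoate (CNP0129603.2)
Conditions: HF·pyridine, pyridine, THF, 0 °C to 25 °C
Reagents that add atoms: none
Why: Fluoride-mediated desilylation under buffered acidic conditions, which should avoid base-induced O9 to O8 acyl migration and leave the isopropenyl group and the enoate intact.

## Compound list

1 | (+)-3-carene, (1S,6R)-3,7,7-trimethylbicyclo[4.1.0]hept-3-ene | CC1=CC[C@@H]2[C@H](C1)C2(C)C | starting material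
2 | (−)-isocaranylborane (boron on C10, trans to the cyclopropane) | C[C@@H]1C[C@H]2[C@@H](C[C@H]1B)C2(C)C | intermediate
3 | (−)-4-isocaranol, (1S,3R,4R,6R)-3,7,7-trimethylbicyclo[4.1.0]heptan-4-ol | C[C@@H]1C[C@H]2[C@@H](C[C@H]1O)C2(C)C | intermediate
4 | (−)-4-isocaranone, (1S,3R,6R)-3,7,7-trimethylbicyclo[4.1.0]heptan-4-one | C[C@@H]1C[C@H]2[C@@H](CC1=O)C2(C)C | intermediate
5 | (E)-pent-3-en-2-one | C/C=C/C(C)=O | starting material
6 | (1S,3R,6R)-3,7,7-trimethyl-3-[(2S)-4-oxopentan-2-yl]bicyclo[4.1.0]heptan-4-one (Michael adduct) | CC1(C)[C@H]2C[C@](C)([C@@H](C)CC(C)=O)C(=O)C[C@@H]12 | intermediate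
7 | 10-hydroxy-8,11-cycloeremophilan-2-one (aldol, C10 configuration open) | CC1(C)[C@H]2C[C@]3(C)[C@@H](C)CC(=O)CC3(O)C[C@@H]12 | intermediate
8 | (4S,5R,7S,8R)-8,11-cycloeremophil-1(10)-en-2-one | CC1(C)[C@H]2C[C@]3(C)[C@@H](C)CC(=O)C=C3C[C@@H]12 | intermediate
9 | potassium 8,11-cycloeremophila-1,9-dien-2-olate | CC1(C)[C@H]2C[C@]3(C)[C@@H](C)CC([O-])=CC3=C[C@@H]12.[K+] | intermediate
10 | (4S,5R,7S,8R)-8,11-cycloeremophil-9-en-2-one | CC1(C)[C@H]2C[C@]3(C)[C@@H](C)CC(=O)CC3=C[C@@H]12 | intermediate
11 | 9α-boryl-(10αH)-8,11-cycloeremophilan-2-yl borinate (bis-boron adduct) | CC1(C)[C@H]2C[C@]3(C)[C@@H](C)CC(OB)C[C@H]3[C@H](B)[C@@H]12 | intermediate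
12 | (10αH)-8,11-cycloeremophilane-2ξ,9α-diol (both C2 epimers) | CC1(C)[C@H]2C[C@]3(C)[C@@H](C)CC(O)C[C@H]3[C@H](O)[C@@H]12 | intermediate
13 | (10αH)-8,11-cycloeremophilane-2,9-dione | CC1(C)[C@H]2C[C@]3(C)[C@@H](C)CC(=O)C[C@H]3C(=O)[C@@H]12 | intermediate
14 | 2α-hydroxy-(10αH)-8,11-cycloeremophilan-9-one | CC1(C)[C@H]2C[C@]3(C)[C@@H](C)C[C@H](O)C[C@H]3C(=O)[C@@H]12 | intermediate
15 | 2α-(tert-butyldimethylsilyloxy)-(10αH)-8,11-cycloeremophilan-9-one | CC1(C)[C@H]2C[C@]3(C)[C@@H](C)C[C@H](O[Si](C)(C)C(C)(C)C)C[C@H]3C(=O)[C@@H]12 | intermediate
16 | 2α-(tert-butyldimethylsilyloxy)-11-(phenylselanyl)-9-(trimethylsilyloxy)eremophil-8-ene (C7–C11 β, 10αH) | CC(C)([Se]c1ccccc1)[C@H]1C[C@]2(C)[C@@H](C)C[C@H](O[Si](C)(C)C(C)(C)C)C[C@H]2C(O[Si](C)(C)C)=C1 | intermediate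
17 | 2α-(tert-butyldimethylsilyloxy)-11-(phenylseleninyl)-8α-(trimethylsilyloxy)eremophilan-9-one | CC(C)([Se](=O)c1ccccc1)[C@H]1C[C@]2(C)[C@@H](C)C[C@H](O[Si](C)(C)C(C)(C)C)C[C@H]2C(=O)[C@@H]1O[Si](C)(C)C | intermediate
18 | 2α-(tert-butyldimethylsilyloxy)-8α-(trimethylsilyloxy)eremophil-11-en-9-one | C=C(C)[C@H]1C[C@]2(C)[C@@H](C)C[C@H](O[Si](C)(C)C(C)(C)C)C[C@H]2C(=O)[C@@H]1O[Si](C)(C)C | intermediate
19 | 2α-(tert-butyldimethylsilyloxy)-8α-hydroxyeremophil-11-en-9-one | C=C(C)[C@H]1C[C@]2(C)[C@@H](C)C[C@H](O[Si](C)(C)C(C)(C)C)C[C@H]2C(=O)[C@@H]1O | intermediate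
20 | 2α-(tert-butyldimethylsilyloxy)eremophil-11-ene-8α,9α-diol | C=C(C)[C@H]1C[C@]2(C)[C@@H](C)C[C@H](O[Si](C)(C)C(C)(C)C)C[C@H]2[C@H](O)[C@@H]1O | intermediate
21 | (E)-3-methylpent-2-enoic acid | CC/C(C)=C/C(=O)O | starting material
22 | 2α-(tert-butyldimethylsilyloxy)-8α-hydroxyeremophil-11-en-9α-yl (E)-3-methylpent-2-enoate | C=C(C)[C@H]1C[C@]2(C)[C@@H](C)C[C@H](O[Si](C)(C)C(C)(C)C)C[C@H]2[C@H](OC(=O)/C=C(\C)CC)[C@@H]1O | intermediate
23 | (2S,4S,5R,7R,8R,9S,10R)-2,8-dihydroxyeremophil-11-en-9-yl (E)-3-methylpent-2-enoate | C=C(C)[C@H]1C[C@]2(C)[C@@H](C)C[C@H](O)C[C@H]2[C@H](OC(=O)/C=C(\C)CC)[C@@H]1O | target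

## Step count and least certain steps

Total: 13 steps. Longest linear sequence: 13 steps (1 to 23); 5 and 21 are purchased.

**Step 9 (key step).** The most likely failure is ionisation outrunning capture: a free C11 cation would undergo hydride shift or proton loss at C7, which flattens C7 and gives conjugated isopropyl or isopropylidene products. The other risk is simple reversible carbonyl addition without ring opening. Fallback, from 15 to 18: the better precedented silyl iodide opening would be used. TMSCl and NaI in MeCN at −20 °C (iodotrimethylsilane formed in the flask) should cleave the same bond to give 2α-(tert-butyldimethylsilyloxy)-11-iodo-9-(trimethylsilyloxy)eremophil-8-ene F1. Dehydroiodination with DBU in toluene should give 2α-(tert-butyldimethylsilyloxy)-9-(trimethylsilyloxy)eremophila-8,11-diene F2. Rubottom oxidation of F2 with one equivalent of mCPBA at −78 °C rejoins the route at 18, which is desilylated to 19 as in step 10.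

**Step 3.** Two things may go wrong: Michael addition through the less substituted enolate (bond formation at C9 instead of C5), and incomplete control of the C15 configuration, because the facial choice on the enone rests on analogy. Fallback, from 4 to 6: the regiochemistry is fixed before the C–C bond is made. TMSCl, Et3N, DMF at 80 °C should give the thermodynamic enol ether (1S,6R)-3,7,7-trimethyl-4-(trimethylsilyloxy)bicyclo[4.1.0]hept-3-ene F3, which is purified from its regioisomer. Mukaiyama–Michael addition of F3 to 5 with catalytic Sc(OTf)3 at −78 °C and aqueous work-up should give diketone 6, now isolated, and KOH in EtOH at reflux closes it to 8.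

**Step 10.** The risks are over-oxidation of the newly formed isopropenyl group by peracid or by selenium peroxy acids, and competing syn-elimination toward H7. Fallback, from 16 to 19: the two oxidations are separated and the hydroxyl is introduced by enolate chemistry.
- Aqueous citric acid should hydrolyse 16 to 2α-(tert-butyldimethylsilyloxy)-11-(phenylselanyl)eremophilan-9-one F4.
- NaIO4 and NaHCO3 in aqueous MeOH should give the selenoxide 2α-(tert-butyldimethylsilyloxy)-11-(phenylseleninyl)eremophilan-9-one F5, which eliminates to 2α-(tert-butyldimethylsilyloxy)eremophil-11-en-9-one F6.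
- LiN(iPr)2 at −78 °C should deprotonate the C8 methylene kinetically to lithium 2α-(tert-butyldimethylsilyloxy)eremophila-8,11-dien-9-olate F7.
- Hydroxylation of F7 with 2-(phenylsulfonyl)-3-phenyloxaziridine from the α face, followed by NH4Cl, gives 19.

**Step 11.** The risks are reductive cleavage of the C8–O bond, and amide-induced enolisation (epimerisation at C10 or ketol isomerisation) before electron transfer.

**Step 12.** The risks are poor site selectivity (acylation of the axial O8 or of both hydroxyls) and isomerisation of the acyl donor. Fallback, from 20 to 22: tin-mediated activation of the equatorial oxygen. Bu2SnO in toluene at reflux with removal of water should give the 8α,9α-O-dibutylstannylene acetal of 20 F8. (E)-3-Methylpent-2-enoyl chloride F9 (from 21 with oxalyl chloride and catalytic DMF) in CH2Cl2 at 0 °C should acylate the equatorial tin-bound oxygen and give 22 after aqueous work-up.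

## Further compounds

F1 | step 9 | 2α-(tert-butyldimethylsilyloxy)-11-iodo-9-(trimethylsilyloxy)eremophil-8-ene | CC(C)(I)[C@H]1C[C@]2(C)[C@@H](C)C[C@H](O[Si](C)(C)C(C)(C)C)C[C@H]2C(O[Si](C)(C)C)=C1
F2 | step 9 | 2α-(tert-butyldimethylsilyloxy)-9-(trimethylsilyloxy)eremophila-8,11-diene | C=C(C)[C@H]1C[C@]2(C)[C@@H](C)C[C@H](O[Si](C)(C)C(C)(C)C)C[C@H]2C(O[Si](C)(C)C)=C1
F3 | step 3 | (1S,6R)-3,7,7-trimethyl-4-(trimethylsilyloxy)bicyclo[4.1.0]hept-3-ene | CC1=C(O[Si](C)(C)C)C[C@@H]2[C@H](C1)C2(C)C
F4 | step 10 | 2α-(tert-butyldimethylsilyloxy)-11-(phenylselanyl)eremophilan-9-one | CC(C)([Se]c1ccccc1)[C@H]1C[C@]2(C)[C@@H](C)C[C@H](O[Si](C)(C)C(C)(C)C)C[C@H]2C(=O)C1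
F5 | step 10 | 2α-(tert-butyldimethylsilyloxy)-11-(phenylseleninyl)eremophilan-9-one | CC(C)([Se](=O)c1ccccc1)[C@H]1C[C@]2(C)[C@@H](C)C[C@H](O[Si](C)(C)C(C)(C)C)C[C@H]2C(=O)C1
F6 | step 10 | 2α-(tert-butyldimethylsilyloxy)eremophil-11-en-9-one | C=C(C)[C@H]1C[C@]2(C)[C@@H](C)C[C@H](O[Si](C)(C)C(C)(C)C)C[C@H]2C(=O)C1
F7 | step 10 | lithium 2α-(tert-butyldimethylsilyloxy)eremophila-8,11-dien-9-olate | C=C(C)[C@H]1C[C@]2(C)[C@@H](C)C[C@H](O[Si](C)(C)C(C)(C)C)C[C@H]2C([O-])=C1.[Li+]
F8 | step 12 | 8α,9α-O-dibutylstannylene acetal of 2α-(tert-butyldimethylsilyloxy)eremophil-11-ene-8α,9α-diol | C=C(C)[C@H]1C[C@]2(C)[C@@H](C)C[C@H](O[Si](C)(C)C(C)(C)C)C[C@H]2[C@@H]2O[Sn](CCCC)(CCCC)O[C@H]12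
F9 | step 12 | (E)-3-methylpent-2-enoyl chloride | CC/C(C)=C/C(Cl)=O
A1 | alternative 1 | (2S,3S,5S)-5-(tert-butyldimethylsilyloxy)-2,3-dimethylcyclohexan-1-one | C[C@H]1[C@@H](C)C[C@H](O[Si](C)(C)C(C)(C)C)CC1=O
A2 | alternative 1 | (4aR,5S,7S)-7-(tert-butyldimethylsilyloxy)-4a,5-dimethyl-4,4a,5,6,7,8-hexahydronaphthalen-2(3H)-one | O=C1CC[C@]2(C)[C@@H](C)C[C@H](O[Si](C)(C)C(C)(C)C)CC2=C1
A3 | alternative 1 | 2α-(tert-butyldimethylsilyloxy)-7α,8α-epoxy-11,12,13-trinoreremophilan-9α-ol | O1[C@@H]2C[C@]3(C)[C@@H](C)C[C@H](O[Si](C)(C)C(C)(C)C)C[C@H]3[C@H](O)[C@H]12
A4 | alternative 2 | (E)-2-(tert-butyldimethylsilyloxy)penta-1,3-diene | C=C(O[Si](C)(C)C(C)(C)C)/C=C/C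
A5 | alternative 2 | cis-fused endo adduct 6-(tert-butyldimethylsilyloxy)-8,8a-dimethyl-3,4,4a,5,8,8a-hexahydronaphthalen-1(2H)-one (8-methyl trans to 8a-methyl) | C[C@@H]1C=C(O[Si](C)(C)C(C)(C)C)C[C@@H]2CCCC(=O)[C@]12C
A6 | alternative 3 | 9α-benzyloxy-2α-(tert-butyldimethylsilyloxy)-7,8-secoeremophil-7(11)-en-8-al | CC(C)=CC[C@]1(C)[C@@H](C)C[C@H](O[Si](C)(C)C(C)(C)C)C[C@H]1[C@H](OCc1ccccc1)C=O
A7 | alternative 3 | 9α-benzyloxy-2α-(tert-butyldimethylsilyloxy)-7βH-eremophil-11-en-8β-ol (7α-isopropenyl, 8β-hydroxy) | C=C(C)[C@@H]1C[C@]2(C)[C@@H](C)C[C@H](O[Si](C)(C)C(C)(C)C)C[C@H]2[C@H](OCc2ccccc2)[C@H]1O
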